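**Plan**

- Retrosynthesis cuts, in order: the O6–acyl ester bond and C11–C12 (made by alkyne hydromethoxycarbonylation); then C4=C15 and C11≡C13; then C8–C9 and C6–C7 of the carbocycle C5–C6–C7–C8–C9–C10, which contracts it to a cyclobutanone (C6=O, C9H2) fused on C5–C10; last the cyclobutane bonds C5–C6 and C9–C10.
- Enabling feature: C5–C10, with its methyl-bearing quaternary C10, is the α,β-bond of a β-methylcyclohexenone whose carbonyl carbon is C4 (later the exocyclic methylene carbon). The acyloxy carbon C6 sits on C5, where an enone–allene photocycloaddition places the four-ring carbonyl. C7, C8 and C11 are then inserted as one alkenyl unit, driven by four-ring strain.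
- Forward: ring A (C1–C5, C10) from (R)-carvone → [2+2] on C5=C10 → cyclobutanone → alkenyl carbinol → two-carbon ring expansion to the second six-membered ring → C6 reduction, C11 homologation, C4 methylenation → esterification at O6 → C12 ester.
- Stereochemistry: C3 from carvone (Criegee rearrangement, retention); C1 by Luche reduction (cis to O3); C10 by photocycloaddition anti to both silyloxy groups; C5 and C7 by equilibration α to the C6 ketone; C6 by dissolving-metal reduction (equatorial alcohol).

Key step: step 9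

Remark: eudesmane numbering is used for all intermediates (ring A = C1–C5, C10; second ring = C5–C10; side chain C11–C13; angular methyl C14; exocyclic methylene C15); β is the face of C14.

**Route**

Step 1
Reactants: 1 (R)-(−)-carvone
Product: 3 (5R)-5-acetoxy-2-methylcyclohex-2-en-1-one, via methoxy hydroperoxide 2 (not isolated)
Conditions: O3, CH2Cl2/MeOH, −78 °C; then Ac2O, Et3N, DMAP (cat.), −78 → 25 °C
Reagents that add atoms: ozone O=[O+][O-]; methanol CO
Why: Criegee rearrangement: ozonolysis of the electron-rich isopropenyl group in methanol gives the α-methoxy hydroperoxide, whose peracetate rearranges with migration of the ring carbon to oxygen with retention, so the carvone stereocentre becomes the C3 carbinol centre (O on the β face) while the conjugated enone C=C is spared at −78 °C.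

Step 2
Reactants: 3 (5R)-5-acetoxy-2-methylcyclohex-2-en-1-one
Product: 5 (1R,5R)-2-methylcyclohex-2-ene-1,5-diol, via hydroxy acetate 4 (not isolated)
Conditions: NaBH4, CeCl3·7H2O, MeOH, −78 °C; then K2CO3, 25 °C
Reagents that add atoms: none
Why: Luche 1,2-reduction delivers hydride axially to the half-chair with the acetoxy group equatorial and should give the cis (1,3-diequatorial) allylic alcohol, as in carvone → cis-carveol, which sets C1 (O on the β face); carbonate methanolysis then frees the C3 hydroxyl in the same flask.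

Step 3
Reactants: 5 (1R,5R)-2-methylcyclohex-2-ene-1,5-diol
Product: 6 (1R,5R)-1,5-bis(tert-butyldimethylsilyloxy)-2-methylcyclohex-2-ene
Conditions: TBSCl, imidazole, DMF, 25 °C
Reagents that add atoms: tert-butyldimethylsilyl chloride CC(C)(C)[Si](C)(C)Cl
Why: Standard silylation of both secondary alcohols; no stereocentre is affected.

Step 4
Reactants: 6 (1R,5R)-1,5-bis(tert-butyldimethylsilyloxy)-2-methylcyclohex-2-ene
Product: 7 (4R,6S)-4,6-bis(tert-butyldimethylsilyloxy)-3-methylcyclohex-2-en-1-one
Conditions: Rh2(cap)4 (1 mol%), t-BuOOH (70% aq.), K2CO3, CH2Cl2, 25 °C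
Reagents that add atoms: tert-butyl hydroperoxide CC(C)(C)OO
Why: Dirhodium-caprolactamate/TBHP allylic C–H oxidation should attack the ring methylene next to the vinylic CH (C4), as in 1-methylcyclohexene → 3-methylcyclohex-2-enone, giving the β-methyl enone with its carbonyl at C4; the allylic C1–H is shielded by its silyl ether and the neighbouring methyl.

Step 5
Reactants: 7 (4R,6S)-4,6-bis(tert-butyldimethylsilyloxy)-3-methylcyclohex-2-en-1-one; 8 allene
Product: 9 cis-fused photoadduct (1β,3β-bis-OTBS, 4-oxo, 5β-H, 10β-methyl, C6 exocyclic methylene; four-membered ring C5–C6–C9–C10 on the α face)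
Conditions: hν (350 nm, Pyrex), excess allene, THF, −78 °C
Reagents that add atoms: none
Why: Enone–allene [2+2] photocycloaddition: head-to-head regiochemistry (central allene carbon to the enone α-carbon C5) and approach anti to the γ-silyloxy group at C1 (and the C3 silyloxy group) should create the quaternary C10 with its methyl syn to O1 in a cis-fused cyclobutane.

Step 6
Reactants: 9 cis-fused photoadduct
Product: 10 C4 ethylene ketal of 9
Conditions: TMSOTf (5 mol%), 1,2-bis(trimethylsilyloxy)ethane, CH2Cl2, −78 → −20 °C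
Reagents that add atoms: 1,2-bis(trimethylsilyloxy)ethane C[Si](C)(C)OCCO[Si](C)(C)C
Why: Silyl-triflate-catalysed ketalisation with the bis-silyl glycol masks the C4 ketone under cold, aprotic conditions that spare the silyl ethers and the exocyclic alkene, so that step 7 does not produce a retro-Claisen-prone 2-acylcyclobutanone and C4 stays sp3 while C6 is a ketone.

Step 7
Reactants: 10 C4 ethylene ketal of 9
Product: 12 fused cyclobutanone (C6 ketone on C5, C9H2 on C10), via spiro ozonide 11 (not isolated)
Conditions: O3, CH2Cl2, −78 °C; then PPh3, −78 → 25 °C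
Reagents that add atoms: ozone O=[O+][O-]
Why: Ozonolysis of the only alkene (1,1-disubstituted, exocyclic) with reductive work-up unveils the cyclobutanone without touching a stereocentre.

Step 8
Reactants: 12 fused cyclobutanone; 13 2-bromo-3,3-diethoxyprop-1-ene
Product: 14 tertiary cyclobutanol (C6–OH, C6–[3,3-diethoxyprop-1-en-2-yl]; alkenyl group on the face of H5 and C14)
Conditions: 13, t-BuLi (2 equiv), Et2O, −78 °C; then 12, THF, −78 °C; aq. NH4Cl
Reagents that add atoms: none
Why: Bromine–lithium exchange gives the α-lithiated acrolein acetal (an acrolein α-anion equivalent), which should add 1,2 to the strained, highly electrophilic cyclobutanone from its convex face; the carbinol centre so formed is erased in step 9.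

Step 9
Reactants: 14 tertiary cyclobutanol
Product: 16 trans-fused 7β-(diethoxymethyl)-4,4-ethylenedioxy-1β,3β-bis-OTBS-eudesman-6-one skeleton (5α-H), via cis-fused ketone 15 (not isolated)
Conditions: [Rh(OH)(cod)]2 (5 mol%), rac-BINAP (12 mol%), toluene, 90 °C; then NaOMe (0.3 equiv), MeOH, 25 °C
Reagents that add atoms: none
Why: Proposed new method: the rhodium(I) alkoxide of the tertiary cyclobutanol should undergo β-carbon elimination of the C6–C9 bond (release of about 26 kcal/mol of ring strain), giving a C9 alkylrhodium that has no β-hydrogen (C10 is quaternary) and an α-substituted vinyl ketone (C6=O, C7=C8), and intramolecular conjugate carbometalation at C8 followed by protonation of the rhodium enolate by the next carbinol turns the catalyst over. The closest known reaction types are the Rh(I)-catalysed ring expansion of 1-allenylcyclobutanols to cyclohexenones (β-carbon elimination, then conjugate addition of the alkylrhodium) and the alkoxy-radical n+2 ring expansion of 1-vinylcycloalkanols; the metal-mediated vinyl carbinol case is the untested part. The six-membered ring C5–C6–C7–C8–C9–C10 is closed by C8–C9 bond formation in a 6-endo-trig conjugate addition onto the unsubstituted alkene terminus, a net two-atom expansion of the four-membered ring. No stereocentre needs kinetic control: C10 is untouched, and C5 and C7, both α to the new C6 ketone, are equilibrated by methoxide to the trans-fused decalin with the equatorial 7β-acetal (a stereoconvergent end), so the carbinol epimer of 14 and the face of enolate protonation do not matter. The step needs cleavage of C6–C9 rather than C6–C5, which the preference of metal β-carbon elimination for the less substituted carbon and the bulky C4 ketal next to C5 should secure (a radical variant would break toward the more substituted C5 and is avoided); it also needs ring closure faster than protonolysis of the alkylrhodium, which the aprotic medium and the proximity of the enone should secure.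

Step 10
Reactants: 16 trans-fused 6-ketone
Product: 17 6α-alcohol (7β-diethoxymethyl, 4,4-ethylenedioxy, 1β,3β-bis-OTBS)
Conditions: Li, NH3(l)/THF, t-BuOH, −78 °C; then NH4Cl
Reagents that add atoms: none
Why: Dissolving-metal reduction passes through a configurationally labile ketyl/carbanion and should give the thermodynamically preferred equatorial 6α-alcohol (an axial 6β-hydroxyl would be 1,3-diaxial to C14), whereas hydride reagents, forced to the α face by C14, would give the 6β-epimer; ketal, acetal and silyl ethers are inert.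

Step 11
Reactants: 17 6α-alcohol
Product: 18 6α-(4-methoxybenzyl) ether of 17
Conditions: NaH, PMBCl, Bu4NI (cat.), DMF, 0 → 25 °C
Reagents that add atoms: 4-methoxybenzyl chloride COc1ccc(CCl)cc1
Why: Williamson etherification protects O6 as an ether that is stable to acid and base, can be removed oxidatively later, and prevents retro-aldol cleavage of the β-oxygenated carbonyl compounds of steps 12–14.

Step 12
Reactants: 18 6α-PMB ether
Product: 19 keto aldehyde (4-oxo, 7β-formyl, 6α-OPMB, 1β,3β-bis-OTBS)
Conditions: p-TsOH·H2O (cat.), acetone/H2O (10:1), 25 °C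
Reagents that add atoms: water O
Why: Acid-catalysed hydrolysis should cleave the acyclic acetal and the dioxolane while the PMB ether and secondary TBS ethers survive; the formyl group at C7 stays equatorial (epimerisable, thermodynamic).

Step 13
Reactants: 19 keto aldehyde
Product: 20 7β-ethynyl-4-ketone
Conditions: dimethyl (1-diazo-2-oxopropyl)phosphonate, K2CO3, MeOH, 0 → 25 °C
Reagents that add atoms: dimethyl (1-diazo-2-oxopropyl)phosphonate CC(=O)C(=[N+]=[N-])P(=O)(OC)OC
Why: Seyferth–Gilbert homologation with the Ohira–Bestmann reagent converts the aldehyde into the terminal alkyne (C13 from the reagent); carbonate in methanol at 0 °C is mild enough that the hindered C4 ketone reacts far more slowly and its α-silyloxy centre C3 and the β-alkoxy groups should stay untouched.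

Step 14
Reactants: 20 7β-ethynyl-4-ketone
Product: 21 7β-ethynyl-4(15)-ene (6α-OPMB, 1β,3β-bis-OTBS)
Conditions: Zn, CH2Br2, TiCl4, THF; then 20, CH2Cl2, 0 → 25 °C
Reagents that add atoms: dibromomethane BrCBr
Why: Takai–Lombardo methylenation is non-basic and suited to hindered, enolisable ketones, so C4=C15 should be installed without epimerising C3 or C5 or eliminating the β-PMB ether; the terminal alkyne only consumes excess reagent.

Step 15
Reactants: 21 7β-ethynyl-4(15)-ene
Product: 22 6α-alcohol (7β-ethynyl, 4(15)-ene, 1β,3β-bis-OTBS)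
Conditions: DDQ, CH2Cl2/pH 7 buffer, 0 °C
Reagents that add atoms: none
Why: Oxidative PMB cleavage (single-electron oxidation of the electron-rich arene, then hydrolysis) frees only O6; silyl ethers, the 1,1-disubstituted alkene and the alkyne are inert to DDQ.

Step 16
Reactants: 23 methyl 2-(hydroxymethyl)acrylate
Product: 24 methyl 2-[(tert-butyldimethylsilyloxy)methyl]acrylate
Conditions: TBSCl, imidazole, CH2Cl2, 0 → 25 °C
Reagents that add atoms: tert-butyldimethylsilyl chloride CC(C)(C)[Si](C)(C)Cl
Why: Silylation of the primary allylic alcohol.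

Step 17
Reactants: 24 methyl 2-[(tert-butyldimethylsilyloxy)methyl]acrylate
Product: 25 2-[(tert-butyldimethylsilyloxy)methyl]acrylic acid
Conditions: LiOH, THF/H2O, 0 °C; then 1 M HCl to pH 4
Reagents that add atoms: lithium hydroxide [Li+].[OH-]
Why: Saponification of the methyl ester at 0 °C; the α-substituted acrylate resists conjugate addition of hydroxide and the primary TBS ether should survive.

Step 18
Reactants: 22 6α-alcohol; 25 2-[(tert-butyldimethylsilyloxy)methyl]acrylic acid
Product: 27 6α-{2-[(tert-butyldimethylsilyloxy)methyl]acryloyloxy} ester of 22, via mixed anhydride 26 (not isolated)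
Conditions: 25, 2,4,6-trichlorobenzoyl chloride, Et3N, toluene, 25 °C; then 22, DMAP, toluene, 40 °C
Reagents that add atoms: none
Why: Yamaguchi esterification: DMAP attacks the less hindered acrylic carbonyl of the mixed anhydride and the acylpyridinium acylates the hindered equatorial 6α-hydroxyl with retention at C6; because C7 still carries an alkyne, no lactone can form, which is why the C12 ester is made afterwards.

Step 19
Reactants: 27 6α-ester with 7β-ethynyl group
Product: 28 tris-TBS ether of the target
Conditions: Pd(OAc)2 (3 mol%), 2-(diphenylphosphino)pyridine (12 mol%), MsOH (6 mol%), CO (20 bar), MeOH (10 equiv), THF, 45 °C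
Reagents that add atoms: carbon monoxide [C-]#[O+]; methanol CO
Why: Palladium/2-pyridylphosphine-catalysed hydromethoxycarbonylation of terminal alkynes is Markovnikov-selective (Pd–H places palladium on the internal carbon, then CO insertion and methanolysis), so it should give the 2-substituted acrylate with C11=C13 and the C12 methyl ester in one step; the 1,1-disubstituted alkene and the existing acrylate do not react.

Step 20
Reactants: 28 tris-TBS ether of the target
Product: 29 CNP0247525.1 (target)
Conditions: HF·pyridine, pyridine, THF, 0 → 25 °C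
Reagents that add atoms: none
Why: Buffered fluoride removes the three silyl ethers without touching the two acrylate esters; O6 is acylated and O1/O3 are remote, so neither lactonisation nor acyl migration is expected.

**Compound list**

1 | (R)-(−)-carvone, (5R)-2-methyl-5-(prop-1-en-2-yl)cyclohex-2-en-1-one | CC(=C)[C@@H]1CC=C(C)C(=O)C1 | starting material
2 | (5R)-5-(1-hydroperoxy-1-methoxyethyl)-2-methylcyclohex-2-en-1-one (both epimers at the new acetal carbon) | CC1=CC[C@H](CC1=O)C(C)(OC)OO | intermediate
3 | (5R)-5-acetoxy-2-methylcyclohex-2-en-1-one | C1[C@@H](OC(C)=O)CC(=O)C(C)=C1 | intermediate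
4 | (1R,5R)-5-hydroxy-4-methylcyclohex-3-en-1-yl acetate (cis) | C1[C@@H](OC(C)=O)C[C@@H](O)C(C)=C1 | intermediate
5 | (1R,5R)-2-methylcyclohex-2-ene-1,5-diol (cis) | C1[C@@H](O)C[C@@H](O)C(C)=C1 | intermediate
6 | (1R,5R)-1,5-bis(tert-butyldimethylsilyloxy)-2-methylcyclohex-2-ene | C1[C@@H](O[Si](C)(C)C(C)(C)C)C[C@@H](O[Si](C)(C)C(C)(C)C)C(C)=C1 | intermediate
7 | (4R,6S)-4,6-bis(tert-butyldimethylsilyloxy)-3-methylcyclohex-2-en-1-one | O=C1[C@@H](O[Si](C)(C)C(C)(C)C)C[C@@H](O[Si](C)(C)C(C)(C)C)C(C)=C1 | intermediate
8 | allene (propa-1,2-diene) | C=C=C | starting material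
9 | cis-fused photoadduct, 3,5-bis(TBSO)-6-methyl-8-methylenebicyclo[4.2.0]octan-2-one; 1β,3β-bis-OTBS, 4-oxo, 5β-H, 10β-methyl, cyclobutane on the α face | C=C1[C@@H]2C(=O)[C@@H](O[Si](C)(C)C(C)(C)C)C[C@@H](O[Si](C)(C)C(C)(C)C)[C@]2(C)C1 | intermediate
10 | C4 ethylene ketal (spiro-dioxolane) of 9 | C=C1[C@@H]2C3(OCCO3)[C@@H](O[Si](C)(C)C(C)(C)C)C[C@@H](O[Si](C)(C)C(C)(C)C)[C@]2(C)C1 | intermediate
11 | spiro ozonide (1,2,4-trioxolane at C6) of 10, C6 epimers | C1OC2(OO1)[C@@H]3C4(OCCO4)[C@@H](O[Si](C)(C)C(C)(C)C)C[C@@H](O[Si](C)(C)C(C)(C)C)[C@]3(C)C2 | intermediate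
12 | fused cyclobutanone: C6 ketone, C9H2; 4,4-ethylenedioxy, 1β,3β-bis-OTBS, 5β-H, 10β-methyl | O=C1[C@@H]2C3(OCCO3)[C@@H](O[Si](C)(C)C(C)(C)C)C[C@@H](O[Si](C)(C)C(C)(C)C)[C@]2(C)C1 | intermediate
13 | 2-bromo-3,3-diethoxyprop-1-ene (2-bromoacrolein diethyl acetal) | C=C(Br)C(OCC)OCC | starting material
14 | tertiary cyclobutanol: C6–OH and C6–(3,3-diethoxyprop-1-en-2-yl), alkenyl on the face of H5 and C14 | O[C@]1(C(=C)C(OCC)OCC)[C@@H]2C3(OCCO3)[C@@H](O[Si](C)(C)C(C)(C)C)C[C@@H](O[Si](C)(C)C(C)(C)C)[C@]2(C)C1 | intermediate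
15 | cis-fused (5β-H) 7-(diethoxymethyl)-4,4-ethylenedioxy-1β,3β-bis-OTBS-10β-methyldecalin-6-one, C7 epimers | O=C1[C@@H]2C3(OCCO3)[C@@H](O[Si](C)(C)C(C)(C)C)C[C@@H](O[Si](C)(C)C(C)(C)C)[C@]2(C)CCC1C(OCC)OCC | intermediate
16 | trans-fused (5α-H) 7β-(diethoxymethyl)-4,4-ethylenedioxy-1β,3β-bis-OTBS-10β-methyldecalin-6-one | O=C1[C@H]2C3(OCCO3)[C@@H](O[Si](C)(C)C(C)(C)C)C[C@@H](O[Si](C)(C)C(C)(C)C)[C@]2(C)CC[C@H]1C(OCC)OCC | intermediate
17 | 6α-alcohol of 16 | O[C@@H]1[C@H]2C3(OCCO3)[C@@H](O[Si](C)(C)C(C)(C)C)C[C@@H](O[Si](C)(C)C(C)(C)C)[C@]2(C)CC[C@H]1C(OCC)OCC | intermediate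
18 | 6α-(4-methoxybenzyl) ether of 17 | COc1ccc(CO[C@@H]2[C@H]3C4(OCCO4)[C@@H](O[Si](C)(C)C(C)(C)C)C[C@@H](O[Si](C)(C)C(C)(C)C)[C@]3(C)CC[C@H]2C(OCC)OCC)cc1 | intermediate
19 | 6α-PMBO-1β,3β-bis-OTBS-4-oxo-7β-formyl trans-decalin | COc1ccc(CO[C@@H]2[C@H]3C(=O)[C@@H](O[Si](C)(C)C(C)(C)C)C[C@@H](O[Si](C)(C)C(C)(C)C)[C@]3(C)CC[C@H]2C=O)cc1 | intermediate
20 | 6α-PMBO-1β,3β-bis-OTBS-7β-ethynyl trans-decalin-4-one | COc1ccc(CO[C@@H]2[C@H]3C(=O)[C@@H](O[Si](C)(C)C(C)(C)C)C[C@@H](O[Si](C)(C)C(C)(C)C)[C@]3(C)CC[C@H]2C#C)cc1 | intermediate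
21 | 6α-PMBO-1β,3β-bis-OTBS-7β-ethynyl-4(15)-ene | COc1ccc(CO[C@@H]2[C@H]3C(=C)[C@@H](O[Si](C)(C)C(C)(C)C)C[C@@H](O[Si](C)(C)C(C)(C)C)[C@]3(C)CC[C@H]2C#C)cc1 | intermediate
22 | 1β,3β-bis-OTBS-7β-ethynyl-4(15)-en-6α-ol | O[C@@H]1[C@H]2C(=C)[C@@H](O[Si](C)(C)C(C)(C)C)C[C@@H](O[Si](C)(C)C(C)(C)C)[C@]2(C)CC[C@H]1C#C | intermediate
23 | methyl 2-(hydroxymethyl)acrylate | C=C(CO)C(=O)OC | starting material
24 | methyl 2-[(tert-butyldimethylsilyloxy)methyl]acrylate | C=C(CO[Si](C)(C)C(C)(C)C)C(=O)OC | intermediate
25 | 2-[(tert-butyldimethylsilyloxy)methyl]acrylic acid | C=C(CO[Si](C)(C)C(C)(C)C)C(=O)O | intermediate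
26 | mixed anhydride of 25 with 2,4,6-trichlorobenzoic acid | C=C(CO[Si](C)(C)C(C)(C)C)C(=O)OC(=O)c1c(Cl)cc(Cl)cc1Cl | intermediate
27 | 6α-{2-[(TBSO)methyl]acryloyloxy}-1β,3β-bis-OTBS-7β-ethynyl-4(15)-ene | C=C(CO[Si](C)(C)C(C)(C)C)C(=O)O[C@@H]1[C@H]2C(=C)[C@@H](O[Si](C)(C)C(C)(C)C)C[C@@H](O[Si](C)(C)C(C)(C)C)[C@]2(C)CC[C@H]1C#C | intermediate
28 | tris-TBS ether of the target (1-O, 3-O and acrylate CH2O silylated) | C=C(CO[Si](C)(C)C(C)(C)C)C(=O)O[C@@H]1[C@H]2C(=C)[C@@H](O[Si](C)(C)C(C)(C)C)C[C@@H](O[Si](C)(C)C(C)(C)C)[C@]2(C)CC[C@H]1C(=C)C(=O)OC | intermediate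
29 | CNP0247525.1: methyl 1β,3β-dihydroxy-6α-[2-(hydroxymethyl)acryloyloxy]eudesma-4(15),11(13)-dien-12-oate | C=C(CO)C(=O)O[C@@H]1[C@H]2C(=C)[C@@H](O)C[C@@H](O)[C@]2(C)CC[C@H]1C(=C)C(=O)OC | target

**Step count and risks**

Total step count: 20. Longest linear sequence: 18 (steps 1–15 and 18–20); steps 16–17 are a two-step side branch.

Steps most likely to fail:

1. Step 9 (proposed new method). The metal alkoxide may cleave the C6–C5 bond instead of C6–C9 (wrong regiochemistry of C–C cleavage), the alkylrhodium may be protonated before it closes the ring (simple ring opening), or ethoxide may be lost from the enolate. Fallback with known chemistry, from 12 and returning at 16: two successive Lewis-acid-promoted diazomethane homologations (Büchner–Curtius–Schlotterbeck, CH2N2, BF3·OEt2, Et2O, −40 °C), each with migration of the less substituted methylene, would give first the cis-fused cyclopentanone F1 and then the cis-fused cyclohexanone F2, so the ring is still made by ring expansion. Kinetic enolisation at C7 (LDA, TMSCl, THF, −78 °C) would give the trimethylsilyl enol ether F3. A Mukaiyama-type reaction of F3 with triethyl orthoformate and BF3·OEt2 would give keto acetal 15, which is equilibrated with NaOMe/MeOH to 16.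

2. Step 10. The reduction may show poor facial control, pinacol coupling, or cleavage of a C–O bond under the dissolving-metal conditions. Fallback from 16, returning at 17: NaBH4 (MeOH, 0 °C) would attack anti to C14 and give the axial 6β-alcohol F4. Meerwein–Ponndorf–Verley/Oppenauer equilibration (Al(Oi-Pr)3, i-PrOH, catalytic acetone, toluene, reflux) would then convert F4 by reversible hydride transfer into the more stable equatorial 6α-alcohol 17.

3. Step 19. The hydromethoxycarbonylation may lose regiocontrol at the hindered alkyne (linear ester), or the acidic methanol may cause desilylation or conjugate addition. Fallback from 27, returning at 28: Markovnikov hydroiodination of the terminal alkyne (B-iodo-9-BBN, hexane/CH2Cl2, −20 °C; then AcOH) would give the 2-iodoalkene F5. Palladium-catalysed methoxycarbonylation of F5 under basic conditions (Pd(PPh3)4, CO 1 atm, MeOH, Et3N, DMF, 50 °C) would then give 28 with the ester fixed on C11.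

Further compounds
F1 | step 9 | cis-fused cyclopentanone (one-carbon homologue of 12, C6 ketone on C5) | O=C1[C@@H]2C3(OCCO3)[C@@H](O[Si](C)(C)C(C)(C)C)C[C@@H](O[Si](C)(C)C(C)(C)C)[C@]2(C)CC1
F2 | step 9 | cis-fused 4,4-ethylenedioxy-1β,3β-bis-OTBS-10β-methyldecalin-6-one (C7 unsubstituted) | O=C1[C@@H]2C3(OCCO3)[C@@H](O[Si](C)(C)C(C)(C)C)C[C@@H](O[Si](C)(C)C(C)(C)C)[C@]2(C)CCC1
F3 | step 9 | trimethylsilyl enol ether of F2 (C6=C7) | C[Si](C)(C)OC=1[C@@H]2C3(OCCO3)[C@@H](O[Si](C)(C)C(C)(C)C)C[C@@H](O[Si](C)(C)C(C)(C)C)[C@]2(C)CCC=1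
F4 | step 10 | 6β-alcohol (C6 epimer of 17) | O[C@H]1[C@H]2C3(OCCO3)[C@@H](O[Si](C)(C)C(C)(C)C)C[C@@H](O[Si](C)(C)C(C)(C)C)[C@]2(C)CC[C@H]1C(OCC)OCC
F5 | step 19 | 7β-(1-iodovinyl) analogue of 27 | C=C(CO[Si](C)(C)C(C)(C)C)C(=O)O[C@@H]1[C@H]2C(=C)[C@@H](O[Si](C)(C)C(C)(C)C)C[C@@H](O[Si](C)(C)C(C)(C)C)[C@]2(C)CC[C@H]1C(I)=C
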